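A flat stretch in noisy readings is easily taken for a stop, and that was the danger at this short meeting on the flask charged with 2.0 mM of substrate.

| setting | maple | alder | flask |
|---|---|---|---|
| substrate | 1 mM | 4 mM | 2.0 mM |
| remark | run made earlier | run made earlier |  |
| time |  |  | 8.0 min |

| run | time / min | isomer of the product A / % | target / % |
|---|---|---|---|
| maple | 0.417 | 1.9 | 23.5 |
| maple | 1.33 | 2.5 | 11.2 |
| maple | 2.50 | 5.1 | 6.9 |
| maple | 4.00 | 4.5 | 3.7 |
| maple | 5.00 | 5.3 | 2.9 |
| maple | 6.00 | 7.3 | 4.5 |
| alder | 0.500 | 0.4 | 19.3 |
| alder | 0.833 | 2.1 | 16.9 |
| alder | 1.33 | 4.4 | 12.5 |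
| alder | 2.50 | 4.9 | 5.8 |
| alder | 4.00 | 6.4 | 4.9 |
| alder | 6.00 | 6.2 | 5.9 |

(each reading ± 1 percentage point)

- ratio of isomer of the product A to target at 0.20 s
- ratio of isomer of the product A to target at 8.0 min
- which of isomer of the product A and target there is more of at 8.0 min

- the analysis behind the earlier runs scatters by 1 percentage point, standard deviation

The analyst reported that the maple and alder runs, at 1 mM and 4 mM, agreed in percent of the charge within the scatter, so both could be pooled for the flask. The forecaster argued that “Both plateaus persist from 4 to 6 min”, and put the ratio at 4.000 × 10⁻⁴ for 0.20 s and 1.35 for 8.0 min, with isomer of the product A ahead.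

I objected at the board that [isomer of the product A] did not look flat: from 2.50 min to 6.00 min it gained 2.2 percentage points in the maple run and 1.3 points in the alder run. Each gain is a reading with the scatter on both ends. Pooled, they give 0.00500 min⁻¹ as a fraction of the charge. I named this the creep, the steady gain of [isomer of the product A] per minute on the late stretch, a pseudo-zero-order rate.

A constant rate integrates to a straight line, so from the pooled 5.00% at 2.50 min, I reached 7.75% at 8.0 min. The [target] readings from 4.00 min onward average 4.38%, so my ratio was 1.77, higher than the forecast's. I offered no figure for the early time.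

The flask gives a ratio of 0.0168 at 0.20 s and 1.65 at 8.0 min, with isomer of the product A ahead, 7.61% against 4.62%.

    substrate ⇌ target (K = 2.30, k = 0.230 s⁻¹)
    substrate ⇌ isomer of the product A (K = 46.0, k = 0.00380 s⁻¹)
    substrate ⇌ dormant form (K = 2.60, k = 0.320 s⁻¹)
    target ⇌ isomer of the product B (K = 17.0, k = 0.0430 s⁻¹)

In the flask, [isomer of the product A] went from 5.85% at 4.00 min to 7.61% at 8.00 min, a gain of 0.00440 min⁻¹ as a fraction of the charge, while the creep of 0.00500 min⁻¹ stays a reading from the earlier runs, with their scatter. Carried to the neighbour flask, charged with 1.2 mM of substrate, the same line gives 7.75% of [isomer of the product A] at 8.0 min, and a ratio of 1.77. The neighbour flask holds 7.61% of isomer of the product A against 4.62% of target at 8.00 min, a ratio of 1.65.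

The data come from a simulation from invented constants, and the scatter is random.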